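**Strategy.** The pyran ring of the flavan unit is disconnected at C2–C3 and C4–C4a. An O-aryl oxocarbenium ion (flavan ring A, O1 and C2 with ring B), released from a mixed O-aryl O-methyl acetal, and the (E)-enol acetate of the flavonol-5-acetaldehyde (C3=C4, flavonol already in place) are joined in one acid-catalysed formal [4+2] (oxa-Povarov) annulation that closes the ring and sets C2, C3 and C4. It exploits the 8-oxygen para to C5 and the peri C4 carbonyl of the flavonol, which stabilise the cation at flavan C4, and the nucleophilic C4a of ring A, ortho to O1 and para to the 7-oxygen. All phenols travel as benzyl ethers.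

Key step: step 9

Assumption: which antipode of the chiral acid in step 9 leads to the (2R,3R,4S) series cannot be predicted with confidence and would be fixed by a test run.

**Step 1**
Reactants: 1 gossypetin
Product: 2 3,7,8,3',4'-penta-O-benzylgossypetin (5-OH free)
Conditions: BnBr (5.5 equiv), K2CO3, DMF, argon, rt
Reagents that add atoms: benzyl bromide, BrCc1ccccc1
Why: Williamson etherification should alkylate the five reactive hydroxyls while the 5-OH, hydrogen-bonded to the C4 carbonyl, stays free, as is usual for 5-hydroxyflavonols under carbonate conditions.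

**Step 2**
Reactants: 2 3,7,8,3',4'-penta-O-benzylgossypetin
Product: 3 3,7,8,3',4'-penta-O-benzylgossypetin 5-O-triflate
Conditions: Tf2O, pyridine, CH2Cl2, 0 °C to rt
Reagents that add atoms: triflic anhydride, O=S(=O)(OS(=O)(=O)C(F)(F)F)C(F)(F)F
Why: O-sulfonylation of the remaining chelated phenol should give the aryl triflate that makes C5 available for cross-coupling.

**Step 3**
Reactants: 3 3,7,8,3',4'-penta-O-benzylgossypetin 5-O-triflate; 4 (E)-2-(2-ethoxyethenyl)-4,4,5,5-tetramethyl-1,3,2-dioxaborolane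
Product: 5 5-[(E)-2-ethoxyethenyl]-3,7,8,3',4'-pentakis(benzyloxy)flavone
Conditions: Pd(OAc)2, 2-dicyclohexylphosphino-2',6'-dimethoxybiphenyl, K3PO4, 1,4-dioxane/H2O, 80 °C
Reagents that add atoms: none
Why: Suzuki–Miyaura coupling of the peri-hindered triflate with the alkenyl boronate should install the two-carbon side chain at C5 with a bulky electron-rich phosphine.

**Step 4**
Reactants: 5 5-[(E)-2-ethoxyethenyl]-3,7,8,3',4'-pentakis(benzyloxy)flavone
Product: 6 2-[3,7,8,3',4'-pentakis(benzyloxy)flavon-5-yl]acetaldehyde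
Conditions: 2 M aq. HCl, THF, 40 °C
Reagents that add atoms: water, O
Why: Acid-catalysed enol ether hydrolysis should unmask the arylacetaldehyde without touching the benzyl ethers.

**Step 5**
Reactants: 6 2-[3,7,8,3',4'-pentakis(benzyloxy)flavon-5-yl]acetaldehyde
Product: 7 (E)-2-[3,7,8,3',4'-pentakis(benzyloxy)flavon-5-yl]ethenyl acetate
Conditions: Ac2O, Et3N, 4-(dimethylamino)pyridine (cat.), THF, 50 °C; then I2 (cat.), CH2Cl2, rt
Reagents that add atoms: acetic anhydride, CC(=O)OC(C)=O
Why: O-acylation of the aldehyde enolate should give the enol acetate, and iodine-catalysed equilibration should favour the E isomer, in which the peri-hindered aryl group and the acetoxy group are apart.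

**Step 6**
Reactants: 8 2,3-bis(benzyloxy)benzaldehyde
Product: 10 2,3-bis(benzyloxy)phenol, via 2,3-bis(benzyloxy)phenyl formate 9 (not isolated)
Conditions: 3-chloroperoxybenzoic acid, CH2Cl2, 0 °C to rt; then K2CO3, MeOH, rt
Reagents that add atoms: 3-chloroperoxybenzoic acid, OOC(=O)c1cccc(Cl)c1
Why: Baeyer–Villiger (Dakin-type) oxidation should proceed by migration of the electron-rich ortho-alkoxy aryl group, and the formate is cleaved by methanolysis.

**Step 7**
Reactants: 11 3,4-bis(benzyloxy)benzaldehyde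
Product: 12 3,4-bis(benzyloxy)benzaldehyde dimethyl acetal
Conditions: HC(OMe)3, MeOH, p-toluenesulfonic acid (cat.), rt
Reagents that add atoms: trimethyl orthoformate, COC(OC)OC
Why: Acid-catalysed acetalisation should be driven to completion by the orthoformate as water scavenger.

**Step 8**
Reactants: 12 3,4-bis(benzyloxy)benzaldehyde dimethyl acetal; 10 2,3-bis(benzyloxy)phenol
Product: 14 1,2-bis(benzyloxy)-3-{[3,4-bis(benzyloxy)phenyl](methoxy)methoxy}benzene (racemic mixed acetal), via 1,2-bis(benzyloxy)-4-[chloro(methoxy)methyl]benzene 13 (not isolated)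
Conditions: AcCl, CH2Cl2, 0 °C to rt; concentrate; then 10, iPr2NEt, CH2Cl2, 0 °C; chromatography on Et3N-deactivated silica
Reagents that add atoms: none
Why: Acetal–acyl chloride exchange should give the α-chloro ether, which O-alkylates the phenol to the mixed O-aryl O-methyl acetal; its acetal carbon becomes planar in the next step, so its configuration is irrelevant.

**Step 9**
Reactants: 7 (E)-2-[3,7,8,3',4'-pentakis(benzyloxy)flavon-5-yl]ethenyl acetate; 14 1,2-bis(benzyloxy)-3-{[3,4-bis(benzyloxy)phenyl](methoxy)methoxy}benzene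
Product: 17 (2R,3R,4S)-7,8-bis(benzyloxy)-2-[3,4-bis(benzyloxy)phenyl]-4-[3,7,8,3',4'-pentakis(benzyloxy)flavon-5-yl]chroman-3-yl acetate, via oxocarbenium ion 15 (not isolated), via benzylic cation 16 (not isolated)
Conditions: 3,3'-bis(2,4,6-triisopropylphenyl)-1,1'-binaphthyl-2,2'-diyl N-triflylphosphoramide (C51H57F3NO5PS, 10 mol %) of the handedness required for (2R,3R,4S)-17, 5 Å molecular sieves, toluene/CH2Cl2, −40 to 0 °C
Reagents that add atoms: none
Why: Proposed new method: the chiral acid ionises acetal 14 to the O-aryl oxocarbenium ion 15, held as an ion pair with the phosphoramide anion; C3 of enol acetate 7 (the alkene carbon remote from the aryl group) adds to C2, and the C4 benzylic cation 16, stabilised by the para 8-benzyloxy group and bridged by the peri C4 carbonyl oxygen of the flavonol, is alkylated by C4a of the aryloxy ring with loss of the proton that regenerates the acid. The closest known reaction type is the SnCl4-promoted oxa-Povarov reaction (formal [4+2] of aryl oxocarbenium ions with styrenes), extended here to an enol ester partner under chiral Brønsted acid control, for which asymmetric Prins and oxa-Pictet–Spengler reactions of oxocarbenium ion pairs are the nearest precedent. The pyran ring closes by a 6-exo-tet Friedel–Crafts displacement at C4 of the bridged ion (6-endo with respect to the arene C4a=C8a bond). C2 and C3 are set together in the C2–C3 bond formation: the chiral anion shields one face of 15 (absolute sense), and the acetoxy group should take the endo position over the oxocarbenium oxygen, its carbonyl attracted to the cationic carbon, which places it cis to the C2 aryl group (2,3-cis). C4 follows from the E geometry, because anti bridging and invertive ring closure amount to suprafacial addition and place the C4 aryl group trans to the 3-acetoxy group. The step needs attack through C3 and not C4 of the alkene, secured by the 8-benzyloxy and peri-carbonyl stabilisation of the C4 cation against a poorly stabilised acyloxycarbenium ion, and ring closure at the only free position ortho to O1, which is also para to the 7-benzyloxy group.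

**Step 10**
Reactants: 17 (2R,3R,4S)-7,8-bis(benzyloxy)-2-[3,4-bis(benzyloxy)phenyl]-4-[3,7,8,3',4'-pentakis(benzyloxy)flavon-5-yl]chroman-3-yl acetate
Product: 18 5-{(2R,3R,4S)-7,8-bis(benzyloxy)-2-[3,4-bis(benzyloxy)phenyl]-3-hydroxychroman-4-yl}-3,7,8,3',4'-pentakis(benzyloxy)flavone
Conditions: K2CO3, MeOH/THF, rt
Reagents that add atoms: none
Why: Base-catalysed transesterification should remove the acetate without epimerisation, since no stereocentre carries an acidic hydrogen and the benzyl ethers and the flavone are stable to methanolic carbonate.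

**Step 11**
Reactants: 18 5-{(2R,3R,4S)-7,8-bis(benzyloxy)-2-[3,4-bis(benzyloxy)phenyl]-3-hydroxychroman-4-yl}-3,7,8,3',4'-pentakis(benzyloxy)flavone
Product: 19 5-[(2R,3R,4S)-2-(3,4-dihydroxyphenyl)-3,7,8-trihydroxychroman-4-yl]-2-(3,4-dihydroxyphenyl)-3,7,8-trihydroxy-4H-chromen-4-one (CNP0395591.1)
Conditions: H2 (1 atm), Pd(OH)2/C, THF/MeOH, rt
Reagents that add atoms: none
Why: Hydrogenolysis should cleave the nine benzyl ethers under conditions that, as with benzylated catechins and quercetin, leave the flavan C2–O1 bond, the C4–aryl bond and the flavonol enone intact.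

**Compound list**
1 | gossypetin (3,5,7,8,3',4'-hexahydroxyflavone) | O=c1c(O)c(-c2ccc(O)c(O)c2)oc2c(O)c(O)cc(O)c12 | starting material
2 | 3,7,8,3',4'-penta-O-benzylgossypetin (5-OH free) | O=c1c(OCc2ccccc2)c(-c2ccc(OCc3ccccc3)c(OCc3ccccc3)c2)oc2c(OCc3ccccc3)c(OCc3ccccc3)cc(O)c12 | intermediate
3 | 3,7,8,3',4'-penta-O-benzylgossypetin 5-O-triflate | O=c1c(OCc2ccccc2)c(-c2ccc(OCc3ccccc3)c(OCc3ccccc3)c2)oc2c(OCc3ccccc3)c(OCc3ccccc3)cc(OS(=O)(=O)C(F)(F)F)c12 | intermediate
4 | (E)-2-(2-ethoxyethenyl)-4,4,5,5-tetramethyl-1,3,2-dioxaborolane | CCO/C=C/B1OC(C)(C)C(C)(C)O1 | starting material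
5 | 5-[(E)-2-ethoxyethenyl]-3,7,8,3',4'-pentakis(benzyloxy)flavone | O=c1c(OCc2ccccc2)c(-c2ccc(OCc3ccccc3)c(OCc3ccccc3)c2)oc2c(OCc3ccccc3)c(OCc3ccccc3)cc(/C=C/OCC)c12 | intermediate
6 | 2-[3,7,8,3',4'-pentakis(benzyloxy)flavon-5-yl]acetaldehyde | O=c1c(OCc2ccccc2)c(-c2ccc(OCc3ccccc3)c(OCc3ccccc3)c2)oc2c(OCc3ccccc3)c(OCc3ccccc3)cc(CC=O)c12 | intermediate
7 | (E)-2-[3,7,8,3',4'-pentakis(benzyloxy)flavon-5-yl]ethenyl acetate | O=c1c(OCc2ccccc2)c(-c2ccc(OCc3ccccc3)c(OCc3ccccc3)c2)oc2c(OCc3ccccc3)c(OCc3ccccc3)cc(/C=C/OC(C)=O)c12 | intermediate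
8 | 2,3-bis(benzyloxy)benzaldehyde | O=Cc1cccc(OCc2ccccc2)c1OCc1ccccc1 | starting material
9 | 2,3-bis(benzyloxy)phenyl formate | O=COc1cccc(OCc2ccccc2)c1OCc1ccccc1 | intermediate (not isolated)
10 | 2,3-bis(benzyloxy)phenol | Oc1cccc(OCc2ccccc2)c1OCc1ccccc1 | intermediate
11 | 3,4-bis(benzyloxy)benzaldehyde | O=Cc1ccc(OCc2ccccc2)c(OCc2ccccc2)c1 | starting material
12 | 3,4-bis(benzyloxy)benzaldehyde dimethyl acetal | COC(OC)c1ccc(OCc2ccccc2)c(OCc2ccccc2)c1 | intermediate
13 | 1,2-bis(benzyloxy)-4-[chloro(methoxy)methyl]benzene | COC(Cl)c1ccc(OCc2ccccc2)c(OCc2ccccc2)c1 | intermediate (not isolated)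
14 | 1,2-bis(benzyloxy)-3-{[3,4-bis(benzyloxy)phenyl](methoxy)methoxy}benzene (racemic mixed acetal) | COC(Oc1cccc(OCc2ccccc2)c1OCc1ccccc1)c1ccc(OCc2ccccc2)c(OCc2ccccc2)c1 | intermediate
15 | O-[2,3-bis(benzyloxy)phenyl] oxocarbenium ion of 3,4-bis(benzyloxy)benzaldehyde | C(=[O+]c1cccc(OCc2ccccc2)c1OCc1ccccc1)c1ccc(OCc2ccccc2)c(OCc2ccccc2)c1 | intermediate (not isolated)
16 | benzylic cation after C2–C3 bond formation (drawn open; bridged by the flavonol C4 carbonyl oxygen) | O([C@H](c1ccc(OCc2ccccc2)c(OCc2ccccc2)c1)[C@H](OC(C)=O)[CH+]c1cc(OCc2ccccc2)c(OCc2ccccc2)c2oc(-c3ccc(OCc4ccccc4)c(OCc4ccccc4)c3)c(OCc3ccccc3)c(=O)c12)c1cccc(OCc2ccccc2)c1OCc1ccccc1 | intermediate (not isolated)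
17 | (2R,3R,4S)-7,8-bis(benzyloxy)-2-[3,4-bis(benzyloxy)phenyl]-4-[3,7,8,3',4'-pentakis(benzyloxy)flavon-5-yl]chroman-3-yl acetate | O=c1c(OCc2ccccc2)c(-c2ccc(OCc3ccccc3)c(OCc3ccccc3)c2)oc2c(OCc3ccccc3)c(OCc3ccccc3)cc([C@H]3c4ccc(OCc5ccccc5)c(OCc5ccccc5)c4O[C@H](c4ccc(OCc5ccccc5)c(OCc5ccccc5)c4)[C@@H]3OC(C)=O)c12 | intermediate
18 | 5-{(2R,3R,4S)-7,8-bis(benzyloxy)-2-[3,4-bis(benzyloxy)phenyl]-3-hydroxychroman-4-yl}-3,7,8,3',4'-pentakis(benzyloxy)flavone | O=c1c(OCc2ccccc2)c(-c2ccc(OCc3ccccc3)c(OCc3ccccc3)c2)oc2c(OCc3ccccc3)c(OCc3ccccc3)cc([C@H]3c4ccc(OCc5ccccc5)c(OCc5ccccc5)c4O[C@H](c4ccc(OCc5ccccc5)c(OCc5ccccc5)c4)[C@@H]3O)c12 | intermediate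
19 | 5-[(2R,3R,4S)-2-(3,4-dihydroxyphenyl)-3,7,8-trihydroxychroman-4-yl]-2-(3,4-dihydroxyphenyl)-3,7,8-trihydroxy-4H-chromen-4-one | O=c1c(O)c(-c2ccc(O)c(O)c2)oc2c(O)c(O)cc([C@H]3c4ccc(O)c(O)c4O[C@H](c4ccc(O)c(O)c4)[C@@H]3O)c12 | target

**Step count.** Total: 11 steps. Longest linear sequence: 8 steps (steps 1–5 and 9–11, from gossypetin).

**Steps most likely to fail**

Step 9 (proposed new method). The ion-pair annulation may lose enantio- or diastereocontrol, and the Lewis-basic flavonol carbonyl may tie up the catalytic chiral acid. The fallback uses known chemistry only; it sets out from 6 and comes back at 18. Aldehyde 6 would be O-acylated with (1S)-camphanic chloride (Et3N, 4-(dimethylamino)pyridine, then I2-catalysed equilibration) to the (E)-enol (1S,4R)-camphanate F1. The established Lewis acid oxa-Povarov annulation with acetal 14 (BF3·OEt2 in excess, CH2Cl2, −78 °C) would then run without a chiral catalyst. The covalently bound camphanoyl group turns the two antipodal 2,3-cis-3,4-trans series into diastereomers. The (2R,3R,4S) camphanate ester F2 would be separated by chromatography or crystallisation and methanolysed (K2CO3, MeOH/THF) to 18.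

Step 5. Enol geometry may be poorly controlled, and the arylacetaldehyde may self-condense or oxidise before acylation. The fallback sets out from 3 and comes back at 7. Triflate 3 would be coupled once with an excess of (E)-1,2-bis(4,4,5,5-tetramethyl-1,3,2-dioxaborolan-2-yl)ethene (Pd(OAc)2, the same biaryl phosphine, K3PO4) to the (E)-alkenyl pinacol boronate F3. A Chan–Lam-type C–O coupling with acetate (Cu(OAc)2, AcOH, Et3N, 4 Å sieves, air, CH2Cl2) would give 7 with retention of the E geometry, so that no aldehyde is handled.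

Step 8. The α-chloro ether or the mixed acetal may ionise and hydrolyse during handling, and the phenoxide may be C-alkylated. The fallback sets out from 10 and comes back at 14. Phenol 10 would be alkylated with 3,4-bis(benzyloxy)benzyl chloride (K2CO3, DMF) to the aryl 3,4-bis(benzyloxy)benzyl ether F4. Its electron-rich benzylic C–H bond would be oxidised with DDQ in CH2Cl2/MeOH over 4 Å sieves, the oxocarbenium ion being trapped by methanol to give 14.

**Further compounds**
F1 | step 9 | (E)-2-[3,7,8,3',4'-pentakis(benzyloxy)flavon-5-yl]ethenyl (1S,4R)-4,7,7-trimethyl-3-oxo-2-oxabicyclo[2.2.1]heptane-1-carboxylate | O=c1c(OCc2ccccc2)c(-c2ccc(OCc3ccccc3)c(OCc3ccccc3)c2)oc2c(OCc3ccccc3)c(OCc3ccccc3)cc(/C=C/OC(=O)[C@@]34CC[C@@](C)(C(=O)O3)C4(C)C)c12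
F2 | step 9 | (2R,3R,4S)-7,8-bis(benzyloxy)-2-[3,4-bis(benzyloxy)phenyl]-4-[3,7,8,3',4'-pentakis(benzyloxy)flavon-5-yl]chroman-3-yl (1S,4R)-4,7,7-trimethyl-3-oxo-2-oxabicyclo[2.2.1]heptane-1-carboxylate | O=c1c(OCc2ccccc2)c(-c2ccc(OCc3ccccc3)c(OCc3ccccc3)c2)oc2c(OCc3ccccc3)c(OCc3ccccc3)cc([C@H]3c4ccc(OCc5ccccc5)c(OCc5ccccc5)c4O[C@H](c4ccc(OCc5ccccc5)c(OCc5ccccc5)c4)[C@@H]3OC(=O)[C@@]56CC[C@@](C)(C(=O)O5)C6(C)C)c12
F3 | step 5 | 5-[(E)-2-(4,4,5,5-tetramethyl-1,3,2-dioxaborolan-2-yl)ethenyl]-3,7,8,3',4'-pentakis(benzyloxy)flavone | O=c1c(OCc2ccccc2)c(-c2ccc(OCc3ccccc3)c(OCc3ccccc3)c2)oc2c(OCc3ccccc3)c(OCc3ccccc3)cc(/C=C/B3OC(C)(C)C(C)(C)O3)c12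
F4 | step 8 | 1,2-bis(benzyloxy)-3-{[3,4-bis(benzyloxy)phenyl]methoxy}benzene | C(Oc1cccc(OCc2ccccc2)c1OCc1ccccc1)c1ccc(OCc2ccccc2)c(OCc2ccccc2)c1
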